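**Retrosynthetic overview**

- The symmetric disulfide is cut at S–S into two identical thiols. Each thiol comes from its thioacetate, and that from a primary bromide at the end of the C10 chain.
- The C5 methyl of each 2-pyranone is traced to an enol triflate (Negishi methylation), which comes from a pyran-2,5-dione and that from a lactol.
- The route rests on one feature: in each ring the methoxy-bearing C3 and C4 sit between the C2 lactone carbonyl and C5, and O1 is bonded to the chain-bearing C6. This is the substitution pattern of 3,4-dimethoxyfuran with a 1-hydroxyalkyl group at C2, so the pyranone is made by Achmatowicz ring expansion of that furyl carbinol.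
- The carbinol comes from 2-lithio-3,4-dimethoxyfuran and 11-bromoundecanal. The pyranone is the only ring formed, once per half, before dimerisation.

Key step: step 3

Assumption: 3,4-dimethoxyfuran and MeZnCl (THF solution) are taken as purchasable; the carbinol is carried as a racemate because its stereocentre is erased in step 5.

**Route**

Step 1
Reactants: 1 11-bromoundecan-1-ol
Product: 2 11-bromoundecanal
Conditions: TEMPO (cat.), PhI(OAc)2, CH2Cl2, rt
Reagents that add atoms: none
Why: The oxoammonium-mediated (TEMPO/PhI(OAc)2) alcohol oxidation stops at the aldehyde under neutral anhydrous conditions and leaves the primary bromide untouched.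

Step 2
Reactants: 3 3,4-dimethoxyfuran; 2 11-bromoundecanal
Product: 5 racemic 11-bromo-1-(3,4-dimethoxyfuran-2-yl)undecan-1-ol, via 2-lithio-3,4-dimethoxyfuran 4 (not isolated)
Conditions: n-BuLi (slightly less than 3), THF, −78 to 0 °C; then 2, −78 °C; water quench, base-washed silica
Reagents that add atoms: none
Why: Alpha-lithiation of the furan (C2–H is acidified by the ring oxygen and the C3 methoxy group) and 1,2-addition of the furyllithium to the aldehyde at −78 °C should outpace SN2 attack on the primary bromide; the carbinol centre forms racemic and needs no control.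

Step 3
Reactants: 5 racemic 11-bromo-1-(3,4-dimethoxyfuran-2-yl)undecan-1-ol
Product: 7 2-(10-bromodecyl)-6-hydroxy-4,5-dimethoxy-2H-pyran-3(6H)-one (racemic anomer mixture), via Z-enedione aldehyde 6 (not isolated)
Conditions: NBS (1.0 equiv), NaHCO3, THF/H2O (4:1), 0 °C
Reagents that add atoms: water, O
Why: NBS delivers electrophilic bromine to the only free alpha carbon of the furan (old C5), water adds at the carbinol-bearing C2, and the 2,5-dioxygenated dihydrofuran so formed loses HBr and opens to the Z-enedione 6, whose ketone and aldehyde carbons are the old furan C2 and C5. This is the Achmatowicz rearrangement of a 2-furyl carbinol to a 6-hydroxy-2H-pyran-3(6H)-one, applied here to a 3,4-dialkoxy member of that class. The one ring is closed by 6-exo-trig hemiacetalisation, the secondary hydroxyl oxygen adding to the aldehyde carbonyl and forming the bond that becomes O1–C2 of the target. The only new stereocentre is the anomeric carbon, which equilibrates through the open form to a thermodynamic anomer mixture and is left uncontrolled because step 4 oxidises it; the carbinol centre stays racemic. The step needs oxidation of the furan in preference to the secondary alcohol and the alkyl bromide, and closure by the carbinol oxygen instead of hydration: the doubly methoxy-activated furan is the most nucleophilic site for one equivalent of NBS at 0 °C, the NaHCO3 buffer removes HBr before it can cleave the vinylogous ester, and the cis geometry inherited from the ring keeps the hydroxyl within reach of the aldehyde carbon.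

Step 4
Reactants: 7 2-(10-bromodecyl)-6-hydroxy-4,5-dimethoxy-2H-pyran-3(6H)-one
Product: 8 racemic 6-(10-bromodecyl)-3,4-dimethoxy-2H-pyran-2,5(6H)-dione
Conditions: Dess–Martin periodinane, CH2Cl2, 0 °C to rt; aq. Na2S2O3/NaHCO3 work-up
Reagents that add atoms: none
Why: Dess–Martin oxidation of the hemiacetal hydroxyl to the lactone runs under anhydrous, nearly neutral conditions that should spare both methoxy enol ethers and the bromide, and it removes the anomeric stereocentre.

Step 5
Reactants: 8 racemic 6-(10-bromodecyl)-3,4-dimethoxy-2H-pyran-2,5(6H)-dione
Product: 10 2-(10-bromodecyl)-4,5-dimethoxy-6-oxo-6H-pyran-3-yl trifluoromethanesulfonate, via 5-hydroxy-2-pyranone tautomer 9 (not isolated)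
Conditions: Et3N, CH2Cl2, 0 °C; then Tf2O, −78 to −20 °C
Reagents that add atoms: trifluoromethanesulfonic anhydride, O=S(=O)(OS(=O)(=O)C(F)(F)F)C(F)(F)F
Why: Triethylamine removes the acidic C6–H (alpha to the ketone, giving an aromatic 2-pyranone enol), and O-sulfonylation of that enol by Tf2O (enol triflate formation) traps it whichever tautomer predominates, erasing the last stereocentre.

Step 6
Reactants: 10 2-(10-bromodecyl)-4,5-dimethoxy-6-oxo-6H-pyran-3-yl trifluoromethanesulfonate
Product: 11 6-(10-bromodecyl)-3,4-dimethoxy-5-methyl-2H-pyran-2-one
Conditions: MeZnCl (2 equiv), Pd(PPh3)4 (5 mol %), THF, 60 °C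
Reagents that add atoms: methylzinc chloride, C[Zn]Cl
Why: Negishi coupling, in which zerovalent palladium inserts into the C(sp2)–OTf bond, methyl is transferred from zinc and reductive elimination forms C5–CH3; the organozinc tolerates the lactone, and an unactivated primary alkyl bromide should not undergo oxidative addition with a triphenylphosphine-ligated catalyst at this temperature.

Step 7
Reactants: 11 6-(10-bromodecyl)-3,4-dimethoxy-5-methyl-2H-pyran-2-one
Product: 12 S-[10-(4,5-dimethoxy-3-methyl-6-oxo-6H-pyran-2-yl)decyl] ethanethioate
Conditions: KSAc (potassium thioacetate, 1.2 equiv), DMF, rt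
Reagents that add atoms: potassium thioacetate, CC(=O)[S-].[K+]
Why: SN2 displacement of the primary bromide by the soft, weakly basic thioacetate anion should not touch the fully substituted pyranone.

Step 8
Reactants: 12 S-[10-(4,5-dimethoxy-3-methyl-6-oxo-6H-pyran-2-yl)decyl] ethanethioate
Product: 13 3,4-dimethoxy-5-methyl-6-(10-sulfanyldecyl)-2H-pyran-2-one
Conditions: HCl (1.25 M in MeOH, catalytic), degassed MeOH, argon, 50 °C
Reagents that add atoms: none
Why: Acid-catalysed methanolysis (transesterification) of the thioester frees the thiol without exposing the lactone to methoxide, and any acid-promoted exchange of the ring methoxy groups is degenerate in methanol.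

Step 9
Reactants: 13 3,4-dimethoxy-5-methyl-6-(10-sulfanyldecyl)-2H-pyran-2-one (two molecules)
Product: 14 lehualide K
Conditions: I2 (0.5 equiv), Et3N (1 equiv), CH2Cl2/MeOH, 0 °C to rt; aq. Na2S2O3 wash
Reagents that add atoms: none
Why: Iodine oxidation of the thiol goes through a sulfenyl iodide that is captured by a second thiol to give the symmetric disulfide; the pyranone has no free ring C–H for iodination.

**Compound list**

1 | 11-bromoundecan-1-ol | OCCCCCCCCCCCBr | starting material
2 | 11-bromoundecanal | O=CCCCCCCCCCCBr | intermediate
3 | 3,4-dimethoxyfuran | COc1cocc1OC | starting material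
4 | 2-lithio-3,4-dimethoxyfuran (not isolated) | [Li]c1occ(OC)c1OC | intermediate
5 | 11-bromo-1-(3,4-dimethoxyfuran-2-yl)undecan-1-ol, racemic | COc1coc(C(O)CCCCCCCCCCBr)c1OC | intermediate
6 | (Z)-15-bromo-5-hydroxy-2,3-dimethoxy-4-oxopentadec-2-enal, racemic (not isolated) | O=C/C(OC)=C(OC)\C(=O)C(O)CCCCCCCCCCBr | intermediate
7 | 2-(10-bromodecyl)-6-hydroxy-4,5-dimethoxy-2H-pyran-3(6H)-one, racemic mixture of anomers | OC1OC(CCCCCCCCCCBr)C(=O)C(OC)=C1OC | intermediate
8 | 6-(10-bromodecyl)-3,4-dimethoxy-2H-pyran-2,5(6H)-dione, racemic | O=C1OC(CCCCCCCCCCBr)C(=O)C(OC)=C1OC | intermediate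
9 | 6-(10-bromodecyl)-5-hydroxy-3,4-dimethoxy-2H-pyran-2-one (not isolated) | COc1c(O)c(CCCCCCCCCCBr)oc(=O)c1OC | intermediate
10 | 2-(10-bromodecyl)-4,5-dimethoxy-6-oxo-6H-pyran-3-yl trifluoromethanesulfonate | COc1c(OS(=O)(=O)C(F)(F)F)c(CCCCCCCCCCBr)oc(=O)c1OC | intermediate
11 | 6-(10-bromodecyl)-3,4-dimethoxy-5-methyl-2H-pyran-2-one | COc1c(C)c(CCCCCCCCCCBr)oc(=O)c1OC | intermediate
12 | S-[10-(4,5-dimethoxy-3-methyl-6-oxo-6H-pyran-2-yl)decyl] ethanethioate | COc1c(C)c(CCCCCCCCCCSC(C)=O)oc(=O)c1OC | intermediate
13 | 3,4-dimethoxy-5-methyl-6-(10-sulfanyldecyl)-2H-pyran-2-one | COc1c(C)c(CCCCCCCCCCS)oc(=O)c1OC | intermediate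
14 | lehualide K (achiral) | COc1c(C)c(CCCCCCCCCCSSCCCCCCCCCCc2oc(=O)c(OC)c(OC)c2C)oc(=O)c1OC | target

**Step count and risks**

Total steps: 9. Longest linear sequence: 9 steps, from 1 to 14.

Steps most likely to fail:

1. Step 3. Oxidation may not stop at the furan: the electron-rich enol ether double bond of the opened or closed product could be brominated further, or HBr formed faster than the buffer removes it could hydrolyse a vinylogous ester methoxy group before the lactol closes. The fallback sets out from 5 and comes back at 7, with no halogen and no acid. Sensitised photooxygenation (O2, visible light, metal-free tetraphenylporphyrin, CH2Cl2, −78 °C) adds singlet oxygen across furan C2 and C5 in a [4+2] cycloaddition to give the endoperoxide 11-bromo-1-(5,6-dimethoxy-2,3,7-trioxabicyclo[2.2.1]hept-5-en-1-yl)undecan-1-ol F1. Me2S added in the same flask reduces the O–O bond and releases the same Z-enedione 6, which closes to lactol 7.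

2. Step 6. Oxidative addition of zerovalent palladium into the C–O bond may be slow, because the triflate is flanked by the C4 methoxy group and the C6 chain on an electron-rich ring; attack of the organozinc at sulfur (returning the enol) or reduction could then compete. The fallback sets out from 8 and comes back at 11, and avoids the triflate. Non-basic methylenation of the C5 ketone with Zn/CH2Br2/TiCl4 in THF/CH2Cl2 at 0 °C (a Takai–Lombardo-type reagent that tolerates easily enolised ketones and leaves lactones alone) should give 6-(10-bromodecyl)-3,4-dimethoxy-5-methylidene-5,6-dihydro-2H-pyran-2-one F2. Catalytic RhCl3·3H2O in ethanol at 70 °C would then move the exocyclic double bond into the ring, driven by formation of the aromatic 2-pyranone 11.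

3. Step 2. The basic furyllithium may enolise the aldehyde instead of adding, or the product, a furfuryl alcohol strongly activated by the C3 methoxy group, may ionise during work-up or chromatography and oligomerise. The fallback sets out from 3 and comes back at 5. Friedel–Crafts acylation of 3 with commercial 11-bromoundecanoyl chloride (SnCl4, CH2Cl2, −78 °C; the two alpha positions are equivalent and the first acyl group deactivates the ring) should give the stable, purifiable ketone 11-bromo-1-(3,4-dimethoxyfuran-2-yl)undecan-1-one F3. Reduction with NaBH4 in MeOH at 0 °C just before the key step gives 5, which is used crude.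

**Further compounds**

F1 | step 3 | 11-bromo-1-(5,6-dimethoxy-2,3,7-trioxabicyclo[2.2.1]hept-5-en-1-yl)undecan-1-ol | COC1=C(OC)C2(OOC1O2)C(O)CCCCCCCCCCBr
F2 | step 6 | 6-(10-bromodecyl)-3,4-dimethoxy-5-methylidene-5,6-dihydro-2H-pyran-2-one | C=C1C(CCCCCCCCCCBr)OC(=O)C(OC)=C1OC
F3 | step 2 | 11-bromo-1-(3,4-dimethoxyfuran-2-yl)undecan-1-one | COc1coc(C(=O)CCCCCCCCCCBr)c1OC
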